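Assumption: labdane numbering is used for every compound (C17 on C8, C20 on C10, side chain starts at C11 on C9; α is the face of H5 and H9, β the face of the C10 methyl), and 1, 2 and all reagents are bought.

**Retrosynthetic overview**
1. 12 ⇒ 10: the C13 methyl and the C15 ester are added across a terminal alkyne (syn methylalumination, then ClCO2Me), which sets 13E.
2. 10 ⇒ 7 (key step): the C11–O bond of the acetate (retention) and the 8(17)-alkene arise together from a cyclic hydroperoxy ketal, by a Criegee-type C→O shift and eliminative opening of the resulting 1,3-dioxan-2-ylium ion.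
3. 7 ⇒ 6 ⇒ 4: peroxyketalisation of the γ-hydroxy methyl ketone made from the lactone and MeLi; the acetate carbonyl carbon is the old lactone carbon and its methyl comes from MeLi.
4. 4 ⇒ 1 + 2: α-face alkylation of the sclareolide enolate sets C11.
5. Rings: the trans-decalin (C5, C9, C10) is bought with 1 and no ring of the target is built; two transient oxacycles (tetrahydrofuran ketal, then 1,3-dioxan-2-ylium) are formed and opened in steps 2–4.

**Route**

Step 1
Reactants: 1 (+)-sclareolide; 2 propargyl bromide
Product: 4 (1S,3aR,5aS,9aS,9bR)-3a,6,6,9a-tetramethyl-1-(prop-2-yn-1-yl)decahydronaphtho[2,1-b]furan-2(1H)-one [(11S)-11-propargylsclareolide; propargyl on the α face, cis to H9], via lithium enolate of sclareolide 3 (not isolated)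
Conditions: LiN(i-Pr)2 (1.1 equiv), THF, −78 °C, 45 min; then 2 (1.5 equiv), −78 → −20 °C
Reagents that add atoms: none
Why: Kinetic lithium enolate alkylation (SN2): the planar lactone enolate is attacked on its α face, anti to the axial C8 and C10 methyl groups, which places the propargyl group cis to H9 and sets C11 as S.

Step 2
Reactants: 4 (11S)-11-propargylsclareolide
Product: 6 (3S)-3-[(1R,2R,4aS,8aS)-2-hydroxy-2,5,5,8a-tetramethyldecahydronaphthalen-1-yl]hex-5-yn-2-one (γ-hydroxy methyl ketone; acetyl and propargyl on C11), via dilithiated cyclic hemiketalate 5 (not isolated)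
Conditions: MeLi (2.3 equiv), THF, −78 °C, 1 h; then AcOH (2.5 equiv), −78 °C → rt
Reagents that add atoms: methyllithium, [Li]C
Why: Organolithium addition to a lactone: after deprotonating the alkyne, MeLi adds once to the lactone carbonyl, and the cyclic lithium hemiketalate 5 keeps the ketone masked until the cold acidic quench, so a second addition and C11 epimerisation are avoided (the parent reaction on 1 is standard).

Step 3
Reactants: 6 γ-hydroxy methyl ketone
Product: 7 (1S,3aR,5aS,9aS,9bR)-2-hydroperoxy-2,3a,6,6,9a-pentamethyl-1-(prop-2-yn-1-yl)dodecahydronaphtho[2,1-b]furan (cyclic hydroperoxy ketal; both C12 epimers)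
Conditions: 50% aq H2O2 (5 equiv), camphorsulfonic acid (5 mol %), Et2O, 0 °C, 2 h; cold NaHCO3 and brine washes until peroxide-free aqueous phase, crude used at once
Reagents that add atoms: hydrogen peroxide, OO
Why: Acid-catalysed peroxyketalisation: the γ-hydroxy ketone closes to a five-membered cyclic oxocarbenium ion that is captured by H2O2, a strong α-effect nucleophile, faster than it can lose H11; the new C12 centre is formed as a mixture that converges in step 4.

Step 4
Reactants: 7 cyclic hydroperoxy ketal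
Product: 10 (1S)-1-[(1S,4aS,8aS)-5,5,8a-trimethyl-2-methylidenedecahydronaphthalen-1-yl]but-3-yn-1-yl acetate, via peroxy trifluoroacetate 8 (not isolated), via dioxanylium trifluoroacetate 9 (not isolated)
Conditions: (CF3CO)2O (1.2 equiv), 2,6-lutidine (4 equiv), CH2Cl2, −78 → 0 °C
Reagents that add atoms: none
Why: Proposed new method: an eliminative Criegee rearrangement – O-trifluoroacetylation turns the peroxide O–O bond into a leaving group, the secondary C11 (a far better migrating group than CH3, assisted by the ring-oxygen lone pair) shifts from C12 to oxygen with retention to give the 2-methyl-1,3-dioxan-2-ylium ion 9 bridging O11 and O8, and because its C8–O bond is equatorial the only anti-periplanar β-hydrogens are those of the axial C17 methyl, so lutidine-mediated E2 loss of the tertiary O-alkyl arm releases the neutral C11 acetate and the 8(17)-alkene in one operation; the closest known reactions are the Criegee rearrangement of α-alkoxy hydroperoxides to esters (the peroxide counterpart of the Baeyer–Villiger oxidation, in which the alkoxy group is normally lost by dealkylation or hydrolysis) and the SOCl2/pyridine anti-elimination of 8α-hydroxylabdanes to exocyclic alkenes.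

Step 5
Reactants: 10 alkyne acetate
Product: 12 methyl (2E,5S)-5-acetoxy-3-methyl-5-[(1S,4aS,8aS)-5,5,8a-trimethyl-2-methylidenedecahydronaphthalen-1-yl]pent-2-enoate [methyl (11S,13E)-11-acetoxylabda-8(17),13-dien-15-oate], via alkenyl(dimethyl)alane 11 (not isolated)
Conditions: Me3Al (3 equiv), Cp2ZrCl2 (zirconocene dichloride, 0.5 equiv), CH2Cl2, 0 °C → rt; then ClCO2Me (5 equiv), 0 °C → rt
Reagents that add atoms: trimethylaluminium, C[Al](C)C; methyl chloroformate, COC(Cl)=O
Why: Negishi zirconium-catalysed carboalumination: Me–Al adds syn across the terminal alkyne with methyl on the internal carbon, and the alkenyl–Al bond is acylated by ClCO2Me with retention, so the C13 methyl and the ester end up cis (13E); the hindered 1,1-disubstituted ring alkene does not react.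

**Compound list**

1 | (+)-sclareolide, (3aR,5aS,9aS,9bR) | C[C@@]12CC[C@H]3C(C)(C)CCC[C@]3(C)[C@H]1CC(=O)O2 | starting material
2 | propargyl bromide (3-bromoprop-1-yne) | C#CCBr | starting material
3 | lithium enolate of sclareolide | C[C@@]12CC[C@H]3C(C)(C)CCC[C@]3(C)[C@H]1C=C(O[Li])O2 | intermediate
4 | (11S)-11-propargylsclareolide (propargyl α, cis to H9) | C[C@@]12CC[C@H]3C(C)(C)CCC[C@]3(C)[C@H]1[C@H](CC#C)C(=O)O2 | intermediate
5 | dilithiated cyclic hemiketalate (lithium acetylide and lithium hemiketal alkoxide, C12 epimers) | C[C@@]12CC[C@H]3C(C)(C)CCC[C@]3(C)[C@H]1[C@H](CC#C[Li])C(C)(O[Li])O2 | intermediate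
6 | (3S)-3-[(1R,2R,4aS,8aS)-2-hydroxy-2,5,5,8a-tetramethyldecahydronaphthalen-1-yl]hex-5-yn-2-one | C[C@@]1(O)CC[C@H]2C(C)(C)CCC[C@]2(C)[C@H]1[C@H](CC#C)C(C)=O | intermediate
7 | cyclic hydroperoxy ketal (8α,12-epoxy-12-hydroperoxide, both C12 epimers, 11S) | C[C@@]12CC[C@H]3C(C)(C)CCC[C@]3(C)[C@H]1[C@H](CC#C)C(C)(OO)O2 | intermediate
8 | peroxy trifluoroacetate of 7 | C[C@@]12CC[C@H]3C(C)(C)CCC[C@]3(C)[C@H]1[C@H](CC#C)C(C)(OOC(=O)C(F)(F)F)O2 | intermediate
9 | 2-methyl-1,3-dioxan-2-ylium ion bridging O11 and O8, trifluoroacetate salt | C[C@@]12CC[C@H]3C(C)(C)CCC[C@]3(C)[C@H]1[C@H](CC#C)OC(C)=[O+]2.[O-]C(=O)C(F)(F)F | intermediate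
10 | (1S)-1-[(1S,4aS,8aS)-5,5,8a-trimethyl-2-methylidenedecahydronaphthalen-1-yl]but-3-yn-1-yl acetate | C=C1CC[C@H]2C(C)(C)CCC[C@]2(C)[C@H]1[C@H](CC#C)OC(C)=O | intermediate
11 | (E)-alkenyl(dimethyl)alane (CH3 on C13 and AlMe2 on C14, cis) | C=C1CC[C@H]2C(C)(C)CCC[C@]2(C)[C@H]1[C@H](C/C(C)=C/[Al](C)C)OC(C)=O | intermediate
12 | methyl (11S,13E)-11-acetoxylabda-8(17),13-dien-15-oate (CNP0309821.1) | C=C1CC[C@H]2C(C)(C)CCC[C@]2(C)[C@H]1[C@H](C/C(C)=C/C(=O)OC)OC(C)=O | target

**Totals**
Total step count: 5. Longest linear sequence: 5 steps (1 → 4 → 6 → 7 → 10 → 12).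

**Steps most likely to fail, with fallbacks**

Step 4 (the proposed eliminative Criegee rearrangement). It can fail in three ways:
- methyl instead of C11 migration, which leads back to lactone-type material;
- ionisation of 9 without base control, giving ring-alkene isomers (Δ7, Δ8);
- capture of 9 by trifluoroacetate or water, giving hydroxy esters.

The acid of step 3 is also the one place where C11 could epimerise through the enol ether. The fallback uses known chemistry, sets out from 6 and comes back to the route at 10, so it bypasses 7–9. Classical Baeyer–Villiger oxidation of 6 with m-CPBA and NaHCO3 in CH2Cl2 (0 °C → rt; C11 migrates with retention, the alkyne is inert) gives the hydroxy acetate (1S)-1-[(1S,2R,4aS,8aS)-2-hydroxy-2,5,5,8a-tetramethyldecahydronaphthalen-1-yl]but-3-yn-1-yl acetate F2. SOCl2 and pyridine in CH2Cl2 at −78 °C then dehydrate the equatorial tertiary alcohol through its chlorosulfite, mainly to the exocyclic alkene 10. Minor ring-alkene isomers are removed on AgNO3-impregnated silica.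

Step 5 (carboalumination next to an acetate). Me3Al may attack the C11 acetate, or the reaction may stall because the ester binds aluminium. The fallback sets out from 10 and comes back at 12. K2CO3 in MeOH removes the acetate to give the homopropargylic alcohol (1S)-1-[(1S,4aS,8aS)-5,5,8a-trimethyl-2-methylidenedecahydronaphthalen-1-yl]but-3-yn-1-ol F3, the classical substrate type for this chemistry. Me3Al and Cp2ZrCl2, then I2, give the (E)-vinyl iodide (1S,3E)-4-iodo-3-methyl-1-[(1S,4aS,8aS)-5,5,8a-trimethyl-2-methylidenedecahydronaphthalen-1-yl]but-3-en-1-ol F4. Methoxycarbonylation with PdCl2(PPh3)2, CO (1 atm), MeOH and Et3N at 50 °C gives the hydroxy enoate methyl (2E,5S)-5-hydroxy-3-methyl-5-[(1S,4aS,8aS)-5,5,8a-trimethyl-2-methylidenedecahydronaphthalen-1-yl]pent-2-enoate F5; the E geometry prevents lactonisation. Ac2O, DMAP and pyridine then give 12.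

Step 2 (MeLi on an α-branched, hindered lactone). MeLi may enolise 4 instead of adding, returning 4 possibly epimerised at C11, or it may add twice. The fallback sets out from 4 and comes back at 6. The lactone is opened with Me2AlN(OMe)Me (from AlMe3 and MeNH(OMe)·HCl, CH2Cl2, 0 °C → rt) to the hydroxy Weinreb amide (2S)-2-[(1R,2R,4aS,8aS)-2-hydroxy-2,5,5,8a-tetramethyldecahydronaphthalen-1-yl]-N-methoxy-N-methylpent-4-ynamide F1. MeMgBr (4 equiv, THF, 0 °C) then gives 6 through the stable chelated tetrahedral intermediate.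

**Further compounds**

F1 | step 2 | (2S)-2-[(1R,2R,4aS,8aS)-2-hydroxy-2,5,5,8a-tetramethyldecahydronaphthalen-1-yl]-N-methoxy-N-methylpent-4-ynamide | C[C@@]1(O)CC[C@H]2C(C)(C)CCC[C@]2(C)[C@H]1[C@H](CC#C)C(=O)N(C)OC
F2 | step 4 | (1S)-1-[(1S,2R,4aS,8aS)-2-hydroxy-2,5,5,8a-tetramethyldecahydronaphthalen-1-yl]but-3-yn-1-yl acetate | C[C@@]1(O)CC[C@H]2C(C)(C)CCC[C@]2(C)[C@H]1[C@H](CC#C)OC(C)=O
F3 | step 5 | (1S)-1-[(1S,4aS,8aS)-5,5,8a-trimethyl-2-methylidenedecahydronaphthalen-1-yl]but-3-yn-1-ol | C=C1CC[C@H]2C(C)(C)CCC[C@]2(C)[C@H]1[C@H](CC#C)O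
F4 | step 5 | (1S,3E)-4-iodo-3-methyl-1-[(1S,4aS,8aS)-5,5,8a-trimethyl-2-methylidenedecahydronaphthalen-1-yl]but-3-en-1-ol | C=C1CC[C@H]2C(C)(C)CCC[C@]2(C)[C@H]1[C@H](C/C(C)=C/I)O
F5 | step 5 | methyl (2E,5S)-5-hydroxy-3-methyl-5-[(1S,4aS,8aS)-5,5,8a-trimethyl-2-methylidenedecahydronaphthalen-1-yl]pent-2-enoate | C=C1CC[C@H]2C(C)(C)CCC[C@]2(C)[C@H]1[C@H](C/C(C)=C/C(=O)OC)O
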